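**Plan**

- Retrosynthesis: the three phenols are masked as methoxymethyl (MOM) ethers and C4 is taken to the carbinol. Ring C is then opened at the aryl ether bond O1–C8a, giving an open-chain (S)-1,3-diol whose ring A carries chlorine at C8a. The diol goes back through the aldol to the chalcone (C2–O bond), the chalcone to an aryllithium plus a Weinreb cinnamamide (C4–C4a bond), and ring A to 5-chlororesorcinol (C8–CH3 and C6–prenyl bonds).
- Enabling feature: O1 sits on C8a of ring A, between C8 (methyl) and C4a (chain). Chlorine on that carbon, the middle atom of symmetric 5-chlororesorcinol, first acidifies both neighbours for ortho-lithiation and then acts as the leaving group. The C2 oxygen lies five atoms from C8a, so aryl C–O coupling closes a six-membered ring. The usual polarity (a phenol oxygen attacking C2) is reversed, which removes the choice between two phenols that would scramble the 6-prenyl/8-methyl pattern.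
- Forward order: rings A and B are present from the start. Ring A is substituted by three directed lithiations (prenyl between the OMOM groups, then methyl, then the cinnamoyl chain). The chalcone is hydrated enantioselectively by borylation–oxidation, the ketone is parked as a carbinol, ring C is closed last by palladium-catalysed etherification, C4 is re-oxidised and the MOM groups are removed.
- Stereochemistry: C2 (S) comes from ligand-controlled copper-catalysed conjugate borylation of the E-chalcone, followed by oxidation with retention. No later step makes or breaks a bond at C2, and ring closure at the carbinol level excludes retro-aldol, elimination and chalcone-type ring opening.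

Key step: step 8

Assumption: the ferrocenyl bisphosphine enantiomer named in step 6 is taken to deliver boron to the face of the chalcone that gives the 3S boronate; if the opposite sense were found, its mirror image would be used.

**Route**

Step 1
Reactants: 1 5-chlororesorcinol
Product: 2 1-chloro-3,5-bis(methoxymethoxy)benzene
Conditions: MOMCl (2.5 equiv), i-Pr2NEt (3 equiv), CH2Cl2, 0 °C to rt
Reagents that add atoms: chloromethyl methyl ether (MOMCl) COCCl
Why: Standard O-alkylation of both phenols gives the bis-MOM ether, whose OMOM groups direct the lithiations that follow and should survive every step until the final acid treatment.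

Step 2
Reactants: 2 1-chloro-3,5-bis(methoxymethoxy)benzene; 3 prenyl bromide (1-bromo-3-methylbut-2-ene)
Product: 5 5-chloro-1,3-bis(methoxymethoxy)-2-(3-methylbut-2-en-1-yl)benzene, via aryllithium 4 (not isolated)
Conditions: n-BuLi (1.1 equiv), THF, –20 °C; CuI (10 mol%), then 3, –78 °C to rt
Reagents that add atoms: none
Why: Directed ortho-metalation should occur at the carbon flanked by both OMOM groups (double chelation), and copper-catalysed allylic substitution at the primary carbon of prenyl bromide installs the unrearranged prenyl group, leaving a symmetric arene.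

Step 3
Reactants: 5 5-chloro-1,3-bis(methoxymethoxy)-2-(3-methylbut-2-en-1-yl)benzene
Product: 7 1-chloro-3,5-bis(methoxymethoxy)-2-methyl-4-(3-methylbut-2-en-1-yl)benzene, via aryllithium 6 (not isolated)
Conditions: s-BuLi (1.05 equiv), THF, –78 °C; MeI, –78 °C to rt
Reagents that add atoms: iodomethane CI
Why: The two remaining ring hydrogens are equivalent and each lies between chlorine (inductive acidification) and OMOM (coordination), so a second directed ortho-metalation and methylation can give only one product, with methyl next to chlorine.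

Step 4
Reactants: 8 4-(methoxymethoxy)benzaldehyde; 9 diethyl {2-[methoxy(methyl)amino]-2-oxoethyl}phosphonate
Product: 11 (2E)-N-methoxy-3-[4-(methoxymethoxy)phenyl]-N-methylprop-2-enamide, via sodium phosphonate carbanion 10 (not isolated)
Conditions: NaH, THF, 0 °C to rt
Reagents that add atoms: none
Why: Horner–Wadsworth–Emmons olefination with a stabilised phosphonate anion should give the E-configured Weinreb cinnamamide.

Step 5
Reactants: 7 1-chloro-3,5-bis(methoxymethoxy)-2-methyl-4-(3-methylbut-2-en-1-yl)benzene; 11 (2E)-N-methoxy-3-[4-(methoxymethoxy)phenyl]-N-methylprop-2-enamide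
Product: 14 (2E)-1-[2-chloro-4,6-bis(methoxymethoxy)-3-methyl-5-(3-methylbut-2-en-1-yl)phenyl]-3-[4-(methoxymethoxy)phenyl]prop-2-en-1-one, via aryllithium 12 (not isolated), via lithium hemiaminal 13 (not isolated)
Conditions: s-BuLi (1.05 equiv), THF, –78 °C; 11, –78 °C; AcOH, –78 °C to rt
Reagents that add atoms: none
Why: The only ring hydrogen left is removed by a third directed ortho-metalation, and Weinreb ketone synthesis (1,2-addition to the N-methoxy-N-methylamide, the chelated tetrahedral adduct collapsing only on quench) should give the E-chalcone without over-addition, the low temperature keeping the ortho-chloro aryllithium from losing LiCl.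

Step 6
Reactants: 14 (2E)-1-[2-chloro-4,6-bis(methoxymethoxy)-3-methyl-5-(3-methylbut-2-en-1-yl)phenyl]-3-[4-(methoxymethoxy)phenyl]prop-2-en-1-one
Product: 16 (3S)-1-[2-chloro-4,6-bis(methoxymethoxy)-3-methyl-5-(3-methylbut-2-en-1-yl)phenyl]-3-hydroxy-3-[4-(methoxymethoxy)phenyl]propan-1-one, via β-boryl ketone 15 (not isolated)
Conditions: CuCl (3 mol%), NaOt-Bu (5 mol%), (R)-1-[(SP)-2-(diphenylphosphino)ferrocenyl]ethyldicyclohexylphosphine (4 mol%), B2pin2 (1.1 equiv), MeOH (2 equiv), THF, rt; then NaBO3·4H2O, THF–H2O, rt
Reagents that add atoms: sodium perborate (source of the hydroxyl oxygen) [Na+].[O-]OB=O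
Why: Copper-catalysed enantioselective conjugate borylation of the enone (boryl–copper addition across the C=C bond, the chiral bisphosphine choosing the face at the β-carbon, then protonation by methanol) sets C3 as S, and perborate oxidation of the C–B bond with retention should give the aldol without exposing it to strong base.

Step 7
Reactants: 16 (3S)-1-[2-chloro-4,6-bis(methoxymethoxy)-3-methyl-5-(3-methylbut-2-en-1-yl)phenyl]-3-hydroxy-3-[4-(methoxymethoxy)phenyl]propan-1-one
Product: 17 (1RS,3S)-1-[2-chloro-4,6-bis(methoxymethoxy)-3-methyl-5-(3-methylbut-2-en-1-yl)phenyl]-3-[4-(methoxymethoxy)phenyl]propane-1,3-diol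
Conditions: NaBH4, MeOH–THF, 0 °C to rt
Reagents that add atoms: none
Why: Borohydride reduction parks the future C4 at the carbinol level so that no carbonyl-based dehydration, retro-aldol or ring opening can occur during ring closure; the new carbinol centre forms as a mixture of epimers and is erased again in step 9.

Step 8
Reactants: 17 (1RS,3S)-1-[2-chloro-4,6-bis(methoxymethoxy)-3-methyl-5-(3-methylbut-2-en-1-yl)phenyl]-3-[4-(methoxymethoxy)phenyl]propane-1,3-diol
Product: 18 (2S,4RS)-5,7-bis(methoxymethoxy)-2-[4-(methoxymethoxy)phenyl]-8-methyl-6-(3-methylbut-2-en-1-yl)-3,4-dihydro-2H-chromen-4-ol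
Conditions: [Pd(allyl)Cl]2 (2.5 mol%), RockPhos (2-di-tert-butylphosphino-3-methoxy-6-methyl-2',4',6'-triisopropylbiphenyl, 6 mol%), Cs2CO3 (1.5 equiv), toluene, 90 °C
Reagents that add atoms: none
Why: Zerovalent palladium inserts into the C8a–Cl bond, the hydroxyl on the future C2 binds and is deprotonated by Cs2CO3, and C(aryl)–O reductive elimination from the resulting seven-membered arylpalladium alkoxide forms the O1–C8a bond. The closest known reaction type is the intramolecular Buchwald–Hartwig etherification of 3-(2-halophenyl)propanols to chromans, in which enantioenriched secondary alcohols are known to cyclise with their configuration intact. Ring C closes as a six-membered ring by a formal 6-exo attack of oxygen on the aryl carbon, the C8a–C4a–C4–C3–C2 chain being already in place. No stereocentre is created: C2 stays S because no bond to it is made or broken and, with C4 held as a carbinol, enolisation, retro-aldol, dehydration and chalcone-type ring opening are all impossible, while the two C4 epimers converge in step 9. The step needs C–O reductive elimination to outrun β-hydride elimination of the benzylic alkoxide, which the bulky di-tert-butylbiaryl phosphine and the doubly ortho-substituted aryl group on palladium favour, and it needs the C2 hydroxyl to couple in preference to the C4 hydroxyl, which ring size secures because the latter could only give a four-membered ring. Regiochemistry on ring A needs no control, since C8a is the only carbon bearing a halogen and already has the methyl group as its neighbour.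

Step 9
Reactants: 18 (2S,4RS)-5,7-bis(methoxymethoxy)-2-[4-(methoxymethoxy)phenyl]-8-methyl-6-(3-methylbut-2-en-1-yl)-3,4-dihydro-2H-chromen-4-ol
Product: 19 (2S)-5,7-bis(methoxymethoxy)-2-[4-(methoxymethoxy)phenyl]-8-methyl-6-(3-methylbut-2-en-1-yl)-2,3-dihydro-4H-chromen-4-one
Conditions: Dess–Martin periodinane, pyridine, CH2Cl2, 0 °C to rt
Reagents that add atoms: none
Why: Dess–Martin oxidation of the benzylic secondary alcohol restores the C4 ketone under buffered, non-basic conditions that should leave the prenyl group, the MOM ethers and the C2 stereocentre untouched.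

Step 10
Reactants: 19 (2S)-5,7-bis(methoxymethoxy)-2-[4-(methoxymethoxy)phenyl]-8-methyl-6-(3-methylbut-2-en-1-yl)-2,3-dihydro-4H-chromen-4-one
Product: 20 (2S)-5,7-dihydroxy-2-(4-hydroxyphenyl)-8-methyl-6-(3-methylbut-2-en-1-yl)-2,3-dihydro-4H-chromen-4-one
Conditions: 3 M HCl, MeOH, rt to 40 °C
Reagents that add atoms: none
Why: Acid-catalysed acetal exchange with methanol removes the three MOM ethers under conditions mild enough that the prenyl group should not hydrate or cyclise and the pyranone ring should not open, so the S configuration at C2 is kept.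

**Compound list**

1 | 5-chlororesorcinol (5-chlorobenzene-1,3-diol) | Oc1cc(O)cc(Cl)c1 | starting material
2 | 1-chloro-3,5-bis(methoxymethoxy)benzene | COCOc1cc(Cl)cc(OCOC)c1 | intermediate
3 | prenyl bromide (1-bromo-3-methylbut-2-ene) | CC(C)=CCBr | starting material
4 | [4-chloro-2,6-bis(methoxymethoxy)phenyl]lithium, formed in situ | [Li]c1c(OCOC)cc(Cl)cc1OCOC | intermediate
5 | 5-chloro-1,3-bis(methoxymethoxy)-2-(3-methylbut-2-en-1-yl)benzene | COCOc1cc(Cl)cc(OCOC)c1CC=C(C)C | intermediate
6 | [6-chloro-2,4-bis(methoxymethoxy)-3-(3-methylbut-2-en-1-yl)phenyl]lithium, formed in situ | [Li]c1c(Cl)cc(OCOC)c(CC=C(C)C)c1OCOC | intermediate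
7 | 1-chloro-3,5-bis(methoxymethoxy)-2-methyl-4-(3-methylbut-2-en-1-yl)benzene | COCOc1cc(Cl)c(C)c(OCOC)c1CC=C(C)C | intermediate
8 | 4-(methoxymethoxy)benzaldehyde | COCOc1ccc(C=O)cc1 | starting material
9 | diethyl {2-[methoxy(methyl)amino]-2-oxoethyl}phosphonate | CCOP(=O)(CC(=O)N(C)OC)OCC | starting material
10 | sodium salt of the carbanion of 9, formed in situ | [Na+].CCOP(=O)([CH-]C(=O)N(C)OC)OCC | intermediate
11 | (2E)-N-methoxy-3-[4-(methoxymethoxy)phenyl]-N-methylprop-2-enamide | CON(C)C(=O)/C=C/c1ccc(OCOC)cc1 | intermediate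
12 | [2-chloro-4,6-bis(methoxymethoxy)-3-methyl-5-(3-methylbut-2-en-1-yl)phenyl]lithium, formed in situ | [Li]c1c(Cl)c(C)c(OCOC)c(CC=C(C)C)c1OCOC | intermediate
13 | lithium (2E)-1-[2-chloro-4,6-bis(methoxymethoxy)-3-methyl-5-(3-methylbut-2-en-1-yl)phenyl]-1-[methoxy(methyl)amino]-3-[4-(methoxymethoxy)phenyl]prop-2-en-1-olate (racemic), formed in situ | [Li]OC(/C=C/c1ccc(OCOC)cc1)(N(C)OC)c1c(Cl)c(C)c(OCOC)c(CC=C(C)C)c1OCOC | intermediate
14 | (2E)-1-[2-chloro-4,6-bis(methoxymethoxy)-3-methyl-5-(3-methylbut-2-en-1-yl)phenyl]-3-[4-(methoxymethoxy)phenyl]prop-2-en-1-one | CC(C)=CCc1c(OCOC)c(C)c(Cl)c(c1OCOC)C(=O)/C=C/c1ccc(OCOC)cc1 | intermediate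
15 | (3S)-1-[2-chloro-4,6-bis(methoxymethoxy)-3-methyl-5-(3-methylbut-2-en-1-yl)phenyl]-3-[4-(methoxymethoxy)phenyl]-3-(4,4,5,5-tetramethyl-1,3,2-dioxaborolan-2-yl)propan-1-one, formed in situ | CC(C)=CCc1c(OCOC)c(C)c(Cl)c(c1OCOC)C(=O)C[C@@H](c1ccc(OCOC)cc1)B1OC(C)(C)C(C)(C)O1 | intermediate
16 | (3S)-1-[2-chloro-4,6-bis(methoxymethoxy)-3-methyl-5-(3-methylbut-2-en-1-yl)phenyl]-3-hydroxy-3-[4-(methoxymethoxy)phenyl]propan-1-one | CC(C)=CCc1c(OCOC)c(C)c(Cl)c(c1OCOC)C(=O)C[C@@H](c1ccc(OCOC)cc1)O | intermediate
17 | (1RS,3S)-1-[2-chloro-4,6-bis(methoxymethoxy)-3-methyl-5-(3-methylbut-2-en-1-yl)phenyl]-3-[4-(methoxymethoxy)phenyl]propane-1,3-diol | CC(C)=CCc1c(OCOC)c(C)c(Cl)c(c1OCOC)C(O)C[C@@H](c1ccc(OCOC)cc1)O | intermediate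
18 | (2S,4RS)-5,7-bis(methoxymethoxy)-2-[4-(methoxymethoxy)phenyl]-8-methyl-6-(3-methylbut-2-en-1-yl)-3,4-dihydro-2H-chromen-4-ol | CC(C)=CCc1c(OCOC)c(C)c2c(c1OCOC)C(O)C[C@@H](c1ccc(OCOC)cc1)O2 | intermediate
19 | (2S)-5,7-bis(methoxymethoxy)-2-[4-(methoxymethoxy)phenyl]-8-methyl-6-(3-methylbut-2-en-1-yl)-2,3-dihydro-4H-chromen-4-one | CC(C)=CCc1c(OCOC)c(C)c2c(c1OCOC)C(=O)C[C@@H](c1ccc(OCOC)cc1)O2 | intermediate
20 | (2S)-5,7-dihydroxy-2-(4-hydroxyphenyl)-8-methyl-6-(3-methylbut-2-en-1-yl)-2,3-dihydro-4H-chromen-4-one | CC(C)=CCc1c(O)c(C)c2c(c1O)C(=O)C[C@@H](c1ccc(O)cc1)O2 | target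

**Step count and risks**

Total: 10 steps. Longest linear sequence: 9 steps (steps 1, 2, 3, 5, 6, 7, 8, 9 and 10 from 5-chlororesorcinol); step 4 is a one-step side branch.

Risk 1 (step 8). Oxidative addition into the hindered, electron-rich C–Cl bond may be slow. β-Hydride elimination from the benzylic palladium alkoxide may compete, giving net hydrodechlorination and oxidation of the carbinol. Palladium may also be held back as a five-membered chelate by the C4 alkoxide. The fallback sets out from 16 (racemic 16 is sufficient, so step 6 could then be run with an achiral ligand) and sets the stereocentre after ring closure. Dess–Martin oxidation of 16 gives the 1,3-diketone 1-[2-chloro-4,6-bis(methoxymethoxy)-3-methyl-5-(3-methylbut-2-en-1-yl)phenyl]-3-[4-(methoxymethoxy)phenyl]propane-1,3-dione F1. Its enol oxygen closes the same O–C8a bond by copper-catalysed intramolecular O-arylation (CuI, K2CO3, DMF, 100 °C), the usual entry to flavones from ortho-halophenyl 1,3-diketones, giving the flavone 5,7-bis(methoxymethoxy)-2-[4-(methoxymethoxy)phenyl]-8-methyl-6-(3-methylbut-2-en-1-yl)-4H-chromen-4-one F2. Enantioselective copper hydride conjugate reduction (Cu(OAc)2, the DTBM-SEGPHOS enantiomer that gives 2S, (EtO)2MeSiH, t-BuOH, toluene) then comes back to the route at 19.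

Risk 2 (step 6). Facial selectivity or conversion may be poor in the conjugate borylation, because the carbonyl of this chalcone is twisted out of the plane of ring A by its two ortho substituents. The fallback sets out from 8 and 7 and sets the stereocentre on a small fragment by Noyori transfer hydrogenation. Addition of the lithium enolate of N-methoxy-N-methylacetamide (LDA, THF, –78 °C) to 8 gives racemic 3-hydroxy-N-methoxy-3-[4-(methoxymethoxy)phenyl]-N-methylpropanamide F3. Dess–Martin oxidation gives N-methoxy-3-[4-(methoxymethoxy)phenyl]-N-methyl-3-oxopropanamide F4. Reduction with RuCl[(S,S)-TsDPEN](p-cymene) in HCO2H–Et3N should give (3S)-3-hydroxy-N-methoxy-3-[4-(methoxymethoxy)phenyl]-N-methylpropanamide F5, the sense following the aryl ketone model of this catalyst. Deprotonation of the hydroxyl with i-PrMgCl and addition of aryllithium 12 (made from 7 as in step 5) comes back to the route at 16.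

Risk 3 (step 5). The ortho-chloro aryllithium may lose LiCl (aryne formation) before it adds, or this hindered base may fragment the N-methoxy amide (loss of formaldehyde) and so lower the conversion. The fallback sets out from 11 and 7 and replaces acyl substitution by addition to an aldehyde followed by oxidation. DIBAL-H reduction of 11 (THF, –78 °C) gives (2E)-3-[4-(methoxymethoxy)phenyl]prop-2-enal F6, a much faster electrophile. 1,2-Addition of aryllithium 12 at –78 °C gives racemic (2E)-1-[2-chloro-4,6-bis(methoxymethoxy)-3-methyl-5-(3-methylbut-2-en-1-yl)phenyl]-3-[4-(methoxymethoxy)phenyl]prop-2-en-1-ol F7. Oxidation with MnO2 (CH2Cl2, rt) comes back to the route at 14.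

Further compounds
F1 | step 8 | 1-[2-chloro-4,6-bis(methoxymethoxy)-3-methyl-5-(3-methylbut-2-en-1-yl)phenyl]-3-[4-(methoxymethoxy)phenyl]propane-1,3-dione | CC(C)=CCc1c(OCOC)c(C)c(Cl)c(c1OCOC)C(=O)CC(=O)c1ccc(OCOC)cc1
F2 | step 8 | 5,7-bis(methoxymethoxy)-2-[4-(methoxymethoxy)phenyl]-8-methyl-6-(3-methylbut-2-en-1-yl)-4H-chromen-4-one | CC(C)=CCc1c(OCOC)c(C)c2c(c1OCOC)C(=O)C=C(c1ccc(OCOC)cc1)O2
F3 | step 6 | rac-3-hydroxy-N-methoxy-3-[4-(methoxymethoxy)phenyl]-N-methylpropanamide | CON(C)C(=O)CC(O)c1ccc(OCOC)cc1
F4 | step 6 | N-methoxy-3-[4-(methoxymethoxy)phenyl]-N-methyl-3-oxopropanamide | CON(C)C(=O)CC(=O)c1ccc(OCOC)cc1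
F5 | step 6 | (3S)-3-hydroxy-N-methoxy-3-[4-(methoxymethoxy)phenyl]-N-methylpropanamide | CON(C)C(=O)C[C@@H](c1ccc(OCOC)cc1)O
F6 | step 5 | (2E)-3-[4-(methoxymethoxy)phenyl]prop-2-enal | O=C/C=C/c1ccc(OCOC)cc1
F7 | step 5 | rac-(2E)-1-[2-chloro-4,6-bis(methoxymethoxy)-3-methyl-5-(3-methylbut-2-en-1-yl)phenyl]-3-[4-(methoxymethoxy)phenyl]prop-2-en-1-ol | CC(C)=CCc1c(OCOC)c(C)c(Cl)c(c1OCOC)C(O)/C=C/c1ccc(OCOC)cc1
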